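**Retrosynthetic overview**
1. Hansforester J is a linear tetramer A–B–C–D. A is 5-[(R)-2-hydroxypropyl]resorcinol, B and D are (R)-3-hydroxybutanoate, and C is 6-[(R)-2-hydroxypropyl]-β-resorcylate. The three links are ester C–O bonds, and these are the only strategic cuts.
2. The key disconnection is the hindered aryl ester C(=O)–O bond between C and B. It gives an acid half D–C and an alcohol half B–A. The last operation removes four benzyl ethers and one formate in one flask.
3. The acid half is the alcohol half plus one carbon (ring formylation, then oxidation), so both halves come from one common hydroxy ester.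
4. The common hydroxy ester is cut at its ester C–O bond. A magnesium alkoxide (aryl Grignard plus (R)-propylene oxide) opens (R)-β-butyrolactone at the acyl–O bond in the same flask (new step). These two building blocks supply all four stereocentres.
5. Rings: none is built. Both benzene rings are bought in the aryl bromide, and the oxirane and oxetanone rings are only opened.

Assumption: 1,3-bis(benzyloxy)-5-bromobenzene, (R)-propylene oxide and (R)-β-butyrolactone are taken as catalogue chemicals, the two chiral ones in at least 98% ee.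

**Step 1**
Reactants: 1 1,3-bis(benzyloxy)-5-bromobenzene; 2 (R)-propylene oxide [(R)-2-methyloxirane]; 3 (R)-β-butyrolactone [(R)-4-methyloxetan-2-one]
Product: 7 (R)-1-[3,5-bis(benzyloxy)phenyl]propan-2-yl (R)-3-hydroxybutanoate, via aryl Grignard reagent 4 (not isolated), via bromomagnesium propan-2-olate 5 (not isolated), via chelated bromomagnesium alkoxide 6 (not isolated)
Conditions: Mg, LiCl, THF, 40 °C; CuBr·SMe2 (5 mol %), 2 (1.05 equiv), −30 → 0 °C; 3 (1.0 equiv, syringe pump), −20 → 0 °C; AcOH (1.2 equiv), −40 °C
Reagents that add atoms: magnesium, [Mg] (kept only in 4, 5 and 6, lost on the AcOH quench)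
Why: Proposed new method: a one-flask epoxide/β-lactone relay in which alkoxide 5, formed by copper-catalysed SN2 opening of 2 at its CH2 terminus (stereocentre untouched, R kept), serves directly as the nucleophile for a single, stereoretentive acyl–oxygen opening of 3; the hard, Lewis-acidic Mg–OR unit binds and attacks the lactone carbonyl, the tetrahedral intermediate collapses with release of about 23 kcal/mol of ring strain without touching C4 of the lactone (R kept), the new alkoxide 6 is held in a six-membered Mg chelate with its own ester carbonyl and is inductively deactivated so a second insertion is slower than the first and one equivalent of 3 stops at the mono-adduct, and the slight excess of 2 leaves no Grignard reagent to attack 3; the closest known reaction type is the coordination–insertion ring-opening polymerisation of β-butyrolactone started by Mg, Zn or Y alkoxides (acyl–O cleavage with retention), which has not been run as a single insertion on an alkoxide generated in situ by Grignard opening of an epoxide.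

**Step 2**
Reactants: 7 (R)-1-[3,5-bis(benzyloxy)phenyl]propan-2-yl (R)-3-hydroxybutanoate
Product: 9 (R)-1-[3,5-bis(benzyloxy)-2-formylphenyl]propan-2-yl (R)-3-(formyloxy)butanoate, via bis(iminium) dichloride 8 (not isolated)
Conditions: POCl3 (3 equiv), DMF, 0 °C → rt, 16 h; aq NaOAc, 0 °C
Reagents that add atoms: N,N-dimethylformamide, CN(C)C=O (both formyl carbons); water, O (both formyl oxygens); phosphoryl chloride, O=P(Cl)(Cl)Cl (chloride ions of 8 only)
Why: Vilsmeier–Haack formylation attacks the ring position next to the side chain (para to one benzyloxy group, ortho to the other, while the site between the two benzyloxy groups is sterically shut), and the same reagent captures the free hydroxyl as an alkoxymethyleneiminium salt whose weakly acidic hydrolysis gives the formate, so the D hydroxyl is protected at no step cost and without breaking a C–O bond at either stereocentre.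

**Step 3**
Reactants: 9 (R)-1-[3,5-bis(benzyloxy)-2-formylphenyl]propan-2-yl (R)-3-(formyloxy)butanoate
Product: 10 2,4-bis(benzyloxy)-6-[(R)-2-{[(R)-3-(formyloxy)butanoyl]oxy}propyl]benzoic acid
Conditions: NaClO2, NaH2PO4, 2-methyl-2-butene (20 equiv), t-BuOH–THF–H2O, 0 °C → rt
Reagents that add atoms: sodium chlorite NaClO2, [Na+].[O-]Cl=O
Why: Pinnick oxidation at about pH 4 converts the hindered, electron-rich aldehyde into the acid, while the formate, the ester and the benzyl ethers are inert and the excess alkene traps HOCl before it can chlorinate the ring.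

**Step 4**
Reactants: 10 2,4-bis(benzyloxy)-6-[(R)-2-{[(R)-3-(formyloxy)butanoyl]oxy}propyl]benzoic acid; 7 (R)-1-[3,5-bis(benzyloxy)phenyl]propan-2-yl (R)-3-hydroxybutanoate
Product: 12 (R)-4-{[(R)-1-[3,5-bis(benzyloxy)phenyl]propan-2-yl]oxy}-4-oxobutan-2-yl 2,4-bis(benzyloxy)-6-[(R)-2-{[(R)-3-(formyloxy)butanoyl]oxy}propyl]benzoate, via acid chloride 11 (not isolated)
Conditions: (COCl)2, DMF (cat.), CH2Cl2, 0 °C → rt, evaporate; 7 (1.1 equiv), Et3N, DMAP, CH2Cl2, 0 °C → rt
Reagents that add atoms: oxalyl chloride, O=C(Cl)C(=O)Cl (chlorine of 11 only)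
Why: Acid chloride formation followed by DMAP-catalysed acylation (nucleophilic acyl substitution) is the standard way to esterify 2,6-disubstituted 2,4-dialkoxybenzoic acids with secondary alcohols; the only free hydroxyl present is that of 7, and its carbinol C–O bond is kept, so the B stereocentre stays R.

**Step 5**
Reactants: 12 the fully protected tetramer from step 4
Product: 14 hansforester J, via O-formyl hansforester J 13 (not isolated)
Conditions: H2 (1 atm), 10% Pd/C, EtOAc–MeOH 1:1, rt; then N2, p-TsOH·H2O (5 mol %), rt, 3 h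
Reagents that add atoms: none
Why: Catalytic hydrogenolysis removes the four aryl benzyl ethers and leaves the homobenzylic esters alone; acid-catalysed transesterification with methanol then strips the formate, by far the least hindered and most electrophilic ester, faster than any of the three secondary-alkyl esters reacts, under non-basic conditions that cannot trigger β-elimination or touch a stereocentre.

Stereocentre ledger: the A and C carbinols come from 2 and the B and D carbinols from 3. No later step breaks a C–O bond at a stereocentre, so all four are R, as in the target.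

**Compound list**
1 | 1,3-bis(benzyloxy)-5-bromobenzene | Brc1cc(OCc2ccccc2)cc(OCc2ccccc2)c1 | starting material
2 | (R)-propylene oxide | C[C@@H]1CO1 | starting material
3 | (R)-β-butyrolactone | C[C@@H]1CC(=O)O1 | starting material
4 | 3,5-bis(benzyloxy)phenylmagnesium bromide | Br[Mg]c1cc(OCc2ccccc2)cc(OCc2ccccc2)c1 | intermediate
5 | bromomagnesium (R)-1-[3,5-bis(benzyloxy)phenyl]propan-2-olate | C[C@H](Cc1cc(OCc2ccccc2)cc(OCc2ccccc2)c1)O[Mg]Br | intermediate
6 | bromomagnesium alkoxide of 7 (Mg chelated by the ester carbonyl) | C[C@H](Cc1cc(OCc2ccccc2)cc(OCc2ccccc2)c1)OC(=O)C[C@@H](C)O[Mg]Br | intermediate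
7 | (R)-1-[3,5-bis(benzyloxy)phenyl]propan-2-yl (R)-3-hydroxybutanoate | C[C@H](Cc1cc(OCc2ccccc2)cc(OCc2ccccc2)c1)OC(=O)C[C@@H](C)O | intermediate
8 | bis(iminium) dichloride (aryl CH=NMe2+ and O–CH=NMe2+) | C[C@H](Cc1cc(OCc2ccccc2)cc(OCc2ccccc2)c1C=[N+](C)C)OC(=O)C[C@@H](C)OC=[N+](C)C.[Cl-].[Cl-] | intermediate
9 | (R)-1-[3,5-bis(benzyloxy)-2-formylphenyl]propan-2-yl (R)-3-(formyloxy)butanoate | C[C@H](Cc1cc(OCc2ccccc2)cc(OCc2ccccc2)c1C=O)OC(=O)C[C@@H](C)OC=O | intermediate
10 | 2,4-bis(benzyloxy)-6-[(R)-2-{[(R)-3-(formyloxy)butanoyl]oxy}propyl]benzoic acid | C[C@H](Cc1cc(OCc2ccccc2)cc(OCc2ccccc2)c1C(=O)O)OC(=O)C[C@@H](C)OC=O | intermediate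
11 | acid chloride of 10 | C[C@H](Cc1cc(OCc2ccccc2)cc(OCc2ccccc2)c1C(=O)Cl)OC(=O)C[C@@H](C)OC=O | intermediate
12 | tetra-O-benzyl O-formyl hansforester J | C[C@H](Cc1cc(OCc2ccccc2)cc(OCc2ccccc2)c1)OC(=O)C[C@@H](C)OC(=O)c1c(OCc2ccccc2)cc(OCc2ccccc2)cc1C[C@@H](C)OC(=O)C[C@@H](C)OC=O | intermediate
13 | O-formyl hansforester J (four free phenols, terminal formate) | C[C@H](Cc1cc(O)cc(O)c1)OC(=O)C[C@@H](C)OC(=O)c1c(O)cc(O)cc1C[C@@H](C)OC(=O)C[C@@H](C)OC=O | intermediate
14 | hansforester J | C[C@H](Cc1cc(O)cc(O)c1)OC(=O)C[C@@H](C)OC(=O)c1c(O)cc(O)cc1C[C@@H](C)OC(=O)C[C@@H](C)O | target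

**Total step count:** 5. **Longest linear sequence:** 5 (1 → 7 → 9 → 10 → 12 → 14; 7 is used twice).

**Steps most likely to fail**

Step 1 (proposed new relay).
- Risks: a second lactone insertion, base-induced opening of 3 to crotonate, or bromide attack at the alkyl C–O bond of 3.
- The fallback uses only known chemistry and sets out from alkoxide 5.
- 5 is quenched with AcOH and isolated as the free alcohol (R)-1-[3,5-bis(benzyloxy)phenyl]propan-2-ol F1.
- Heating F1 with 2,2,6-trimethyl-4H-1,3-dioxin-4-one in toluene at 110 °C (acylketene trapping) gives the acetoacetate (R)-1-[3,5-bis(benzyloxy)phenyl]propan-2-yl 3-oxobutanoate F2.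
- Noyori hydrogenation of F2 (H2 4 atm, RuCl2[(R)-BINAP] 0.5 mol %, EtOH–CH2Cl2, 50 °C) sets the (R)-carbinol by catalyst control instead of from the chiral pool. This comes back to the route at 7.

Step 2 (formylation with simultaneous O-formylation).
- Risks: the alkoxyiminium salt may collapse to the secondary chloride or to crotonate, and some formylation may occur between the two benzyloxy groups.
- The fallback brings in the carboxyl carbon as CO and sets out from 7.
- Benzyl chloroformate and pyridine in CH2Cl2 give the benzyl carbonate (R)-1-[3,5-bis(benzyloxy)phenyl]propan-2-yl (R)-3-{[(benzyloxy)carbonyl]oxy}butanoate F3.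
- N-iodosuccinimide with catalytic CF3CO2H in MeCN at 0 °C gives the aryl iodide (R)-1-[3,5-bis(benzyloxy)-2-iodophenyl]propan-2-yl (R)-3-{[(benzyloxy)carbonyl]oxy}butanoate F4.
- Palladium-catalysed alkoxycarbonylation of F4 with a second portion of 7 (Pd(OAc)2, Xantphos, CO 3 atm, iPr2NEt, toluene, 90 °C) forms the hindered ester by alcoholysis of the acyl-palladium species. The product is tetra-O-benzyl O-(benzyloxycarbonyl) hansforester J F5.
- A plain hydrogenolysis (H2, Pd/C, EtOAc–MeOH) removes all five benzyl-type groups. This comes back to the route at 14.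

Step 4 (hindered esterification).
- Risks: slow acylation at the di-ortho-substituted carbonyl, attack of the neighbouring side-chain ester oxygen on the activated acyl group (dihydroisocoumarin formation), and β-elimination under amine base.
- The fallback forms the alkyl C–O bond instead of the acyl C–O bond and sets out from 10.
- The partner is the epimeric alcohol (R)-1-[3,5-bis(benzyloxy)phenyl]propan-2-yl (S)-3-hydroxybutanoate F6. It is obtained from acetoacetate F2 by hydrogenation with RuCl2[(S)-BINAP].
- Mitsunobu esterification (PPh3, DIAD, toluene, 0 °C → rt) lets the carboxylate of 10 displace the activated (S)-carbinol with inversion to R, so the hindered carbonyl is never activated. This comes back to the route at 12.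

**Further compounds**
F1 | step 1 | (R)-1-[3,5-bis(benzyloxy)phenyl]propan-2-ol | C[C@H](Cc1cc(OCc2ccccc2)cc(OCc2ccccc2)c1)O
F2 | step 1 | (R)-1-[3,5-bis(benzyloxy)phenyl]propan-2-yl 3-oxobutanoate | C[C@H](Cc1cc(OCc2ccccc2)cc(OCc2ccccc2)c1)OC(=O)CC(C)=O
F3 | step 2 | (R)-1-[3,5-bis(benzyloxy)phenyl]propan-2-yl (R)-3-{[(benzyloxy)carbonyl]oxy}butanoate | C[C@H](Cc1cc(OCc2ccccc2)cc(OCc2ccccc2)c1)OC(=O)C[C@@H](C)OC(=O)OCc1ccccc1
F4 | step 2 | (R)-1-[3,5-bis(benzyloxy)-2-iodophenyl]propan-2-yl (R)-3-{[(benzyloxy)carbonyl]oxy}butanoate | C[C@H](Cc1cc(OCc2ccccc2)cc(OCc2ccccc2)c1I)OC(=O)C[C@@H](C)OC(=O)OCc1ccccc1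
F5 | step 2 | tetra-O-benzyl O-(benzyloxycarbonyl) hansforester J | C[C@H](Cc1cc(OCc2ccccc2)cc(OCc2ccccc2)c1)OC(=O)C[C@@H](C)OC(=O)c1c(OCc2ccccc2)cc(OCc2ccccc2)cc1C[C@@H](C)OC(=O)C[C@@H](C)OC(=O)OCc1ccccc1
F6 | step 4 | (R)-1-[3,5-bis(benzyloxy)phenyl]propan-2-yl (S)-3-hydroxybutanoate | C[C@H](Cc1cc(OCc2ccccc2)cc(OCc2ccccc2)c1)OC(=O)C[C@H](C)O
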